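**Plan**

- Retrosynthetic cuts: the benzamide C–N bond, then the bond from the lactam nitrogen to the butyl chain. Next the N-methyl bond is cut (back to MeI) and the two ring nitrogens are rejoined. Then the two N–CH2 bonds of the trimethylene bridge are cut (1,3-dibromopropane). Last come the N–N bond and the hydrazide C–N bond of a pyrazolidinone.
- Enabling feature: in the 1,5-diazocan-2-one ring (N1 lactam nitrogen, C2 carbonyl, C3, C4 bearing phenyl, N5 methylated, C6–C8), N1 and N5 stand 1,5 across the ring. An N1–N5 bond would split the eight-membered ring into a pyrazolidin-3-one (N1, C2, C3, C4, N5) fused to a pyrazolidine (N5, C6, C7, C8, N1).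
- Forward order: the pyrazolidinone ring is made first (N-amination, lactamisation). The pyrazolidine ring is made second by double N-alkylation with the C3 unit, which forms N5–C6 and N1–C8. The eight-membered ring appears third, when N5 is methylated and the N1–N5 bond is broken reductively. The side chain is then attached at N1, unmasked and benzoylated.
- Stereochemistry: the single (S) centre at C4 is bought with (S)-3-amino-3-phenylpropanoic acid. None of its four bonds is made or broken anywhere in the route.

Key step: step 4

Remark: the N-Boc oxaziridine of step 2 is treated as a purchasable reagent; if it must be made, two routine steps from diethyl ketomalonate supply it.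
Remark: the configuration at the quaternary nitrogen of compound 9 is not controlled (methyl anti to phenyl is expected to prevail) and does not matter, since both N-epimers give the same amine 10 in step 6.

**Route**

Step 1
Reactants: 1 (S)-3-amino-3-phenylpropanoic acid
Product: 2 methyl (S)-3-amino-3-phenylpropanoate (free base)
Conditions: SOCl2, MeOH, 0 °C → reflux; then aq. NaHCO3 work-up
Reagents that add atoms: methanol, CO
Why: Fischer esterification driven by HCl generated from SOCl2 and methanol, with the amine held as its ammonium salt, so the benzylic centre is not touched.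

Step 2
Reactants: 2 methyl (S)-3-amino-3-phenylpropanoate
Product: 3 methyl (S)-3-[2-(tert-butoxycarbonyl)hydrazinyl]-3-phenylpropanoate
Conditions: N-Boc oxaziridine reagent (1.05 equiv), CH2Cl2, 0 °C → rt
Reagents that add atoms: diethyl 2-(tert-butoxycarbonyl)oxaziridine-3,3-dicarboxylate, CCOC(=O)C1(C(=O)OCC)ON1C(=O)OC(C)(C)C
Why: Electrophilic N-amination of a primary amine by an N-Boc oxaziridine (attack of the amine on the ring nitrogen with release of a ketone that should not trap the substrate as an imine) forms the N–N bond at nitrogen only, so the (S) centre is retained.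

Step 3
Reactants: 3 methyl (S)-3-[2-(tert-butoxycarbonyl)hydrazinyl]-3-phenylpropanoate
Product: 5 (S)-5-phenylpyrazolidin-3-one, via methyl (S)-3-hydrazinyl-3-phenylpropanoate 4 (not isolated)
Conditions: HCl (4 M in 1,4-dioxane), rt; evaporate; then NaHCO3, MeOH, rt → 40 °C
Reagents that add atoms: none
Why: Acidolytic Boc removal gives the hydrazino ester as its hydrochloride, and after neutralisation the terminal NH2 closes onto the methyl ester in a 5-exo-trig lactamisation (hydrazide formation) that should be fast under mild conditions and leaves the benzylic centre alone.

Step 4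
Reactants: 5 (S)-5-phenylpyrazolidin-3-one; 6 1,3-dibromopropane
Product: 8 (4S)-4-phenyl-1,5-diazabicyclo[3.3.0]octan-2-one, via (S)-1-(3-bromopropyl)-5-phenylpyrazolidin-3-one 7 (not isolated)
Conditions: 6 (1.2 equiv), K2CO3 (3 equiv), DMF (about 0.05 M), rt → 70 °C
Reagents that add atoms: none
Why: The sp3 amine nitrogen of 5 (the later N5) is the more nucleophilic centre under carbonate conditions and displaces the first bromide by SN2 to give 7, whose hydrazide N–H (the later N1), now the only acidic site, is deprotonated by K2CO3 and displaces the second bromide intramolecularly. The closest known reaction type is the double N-alkylation of pyrazolidin-3-ones by 1,3-dihalopropanes to tetrahydropyrazolo[1,2-a]pyrazol-1-ones, which extends the carbonate-mediated alkylation of pyrazolidinones at the amine nitrogen. The one new ring, the pyrazolidine, closes in a 5-exo-tet mode, so the complete eight-atom perimeter of the later diazocanone is assembled without any medium-ring cyclisation. No stereocentre is created: the benzylic centre from 1 is a spectator and the bridgehead nitrogen atoms are not configurationally fixed. The step needs N- over O-alkylation of the hydrazide and ring closure over coupling of two pyrazolidinones; the first is secured because N-closure gives a five-membered ring whereas O-closure would give a seven-membered imidate, the second by the high effective molarity of the 5-exo-tet closure together with moderate dilution and only a slight excess of 6. The weak base should leave the CH2 group next to the carbonyl undisturbed, so opening at the benzylic C–N bond by retro-aza-Michael elimination is not expected.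

Step 5
Reactants: 8 (4S)-4-phenyl-1,5-diazabicyclo[3.3.0]octan-2-one
Product: 9 (4S)-5-methyl-2-oxo-4-phenyl-1-aza-5-azoniabicyclo[3.3.0]octane iodide
Conditions: MeI (5 equiv), MeCN, 45 °C, sealed vessel
Reagents that add atoms: iodomethane, CI
Why: Menshutkin quaternisation occurs at the only nucleophilic nitrogen, the sp3 bridgehead N5 (N1 is deactivated by the carbonyl group), as in the known alkylation of N-acyl-N',N'-dialkylhydrazines to acylhydrazinium salts, and it installs the N-methyl group of the target.

Step 6
Reactants: 9 (4S)-5-methyl-2-oxo-4-phenyl-1-aza-5-azoniabicyclo[3.3.0]octane iodide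
Product: 10 (S)-5-methyl-4-phenyl-1,5-diazocan-2-one
Conditions: SmI2 (2.5 equiv, THF), MeOH, −78 → 0 °C, salt added to the reductant
Reagents that add atoms: none
Why: Reductive N–N cleavage of an N-acyl hydrazine derivative by SmI2, in which electron transfer from divalent samarium is followed by loss of the neutral tertiary amine, further reduction of the amidyl fragment to the amidate and protonation by methanol, while the benzylic C–N bond and the phenyl ring should lie beyond the reducing power of SmI2 in THF–MeOH.

Step 7
Reactants: 10 (S)-5-methyl-4-phenyl-1,5-diazocan-2-one; 11 N-(4-bromobutyl)phthalimide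
Product: 12 2-{4-[(4S)-5-methyl-2-oxo-4-phenyl-1,5-diazocan-1-yl]butyl}isoindoline-1,3-dione
Conditions: NaH (1.1 equiv), DMF, 0 °C; then 11 (1.1 equiv), 0 °C → rt
Reagents that add atoms: none
Why: SN2 N-alkylation of a lactam sodium salt by a primary alkyl bromide, the lactam N–H being the only acidic proton and the hindered tertiary N5 being a far poorer nucleophile than the amidate.

Step 8
Reactants: 12 2-{4-[(4S)-5-methyl-2-oxo-4-phenyl-1,5-diazocan-1-yl]butyl}isoindoline-1,3-dione
Product: 13 (S)-1-(4-aminobutyl)-5-methyl-4-phenyl-1,5-diazocan-2-one
Conditions: N2H4·H2O (3 equiv), EtOH, reflux; filter; amine used directly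
Reagents that add atoms: none
Why: Ing–Manske hydrazinolysis (Gabriel amine synthesis) frees the primary amine as phthalhydrazide separates, and the unactivated tertiary lactam should not react with hydrazine.

Step 9
Reactants: 13 (S)-1-(4-aminobutyl)-5-methyl-4-phenyl-1,5-diazocan-2-one; 14 benzoyl chloride
Product: 15 N-{4-[(4S)-5-methyl-2-oxo-4-phenyl-1,5-diazocan-1-yl]butyl}benzamide (CNP0138586.1)
Conditions: 14 (1.05 equiv), 1 M aq. NaOH, CH2Cl2, 0 °C
Reagents that add atoms: none
Why: Schotten–Baumann N-acylation of the primary amine, the only nitrogen that can be acylated since N5 is a tertiary amine and N1 a tertiary amide.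

**Compound list**

1 | (S)-3-amino-3-phenylpropanoic acid | N[C@@H](CC(=O)O)c1ccccc1 | starting material
2 | methyl (S)-3-amino-3-phenylpropanoate | N[C@@H](CC(=O)OC)c1ccccc1 | intermediate
3 | methyl (S)-3-[2-(tert-butoxycarbonyl)hydrazinyl]-3-phenylpropanoate | COC(=O)C[C@@H](c1ccccc1)NNC(=O)OC(C)(C)C | intermediate
4 | methyl (S)-3-hydrazinyl-3-phenylpropanoate (formed as its hydrochloride, not isolated) | COC(=O)C[C@@H](c1ccccc1)NN | intermediate
5 | (S)-5-phenylpyrazolidin-3-one | O=C1C[C@@H](c2ccccc2)NN1 | intermediate
6 | 1,3-dibromopropane | BrCCCBr | starting material
7 | (S)-1-(3-bromopropyl)-5-phenylpyrazolidin-3-one (not isolated) | O=C1C[C@@H](c2ccccc2)N(CCCBr)N1 | intermediate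
8 | (4S)-4-phenyl-1,5-diazabicyclo[3.3.0]octan-2-one | O=C1C[C@@H](c2ccccc2)N2CCCN12 | intermediate
9 | (4S)-5-methyl-2-oxo-4-phenyl-1-aza-5-azoniabicyclo[3.3.0]octane iodide (configuration at N5 not defined) | O=C1C[C@@H](c2ccccc2)[N+]2(C)CCCN12.[I-] | intermediate
10 | (S)-5-methyl-4-phenyl-1,5-diazocan-2-one | CN1CCCNC(=O)C[C@H]1c1ccccc1 | intermediate
11 | N-(4-bromobutyl)phthalimide | O=C1c2ccccc2C(=O)N1CCCCBr | starting material
12 | 2-{4-[(4S)-5-methyl-2-oxo-4-phenyl-1,5-diazocan-1-yl]butyl}isoindoline-1,3-dione | CN1CCCN(CCCCN2C(=O)c3ccccc3C2=O)C(=O)C[C@H]1c1ccccc1 | intermediate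
13 | (S)-1-(4-aminobutyl)-5-methyl-4-phenyl-1,5-diazocan-2-one | CN1CCCN(CCCCN)C(=O)C[C@H]1c1ccccc1 | intermediate
14 | benzoyl chloride | O=C(Cl)c1ccccc1 | starting material
15 | N-{4-[(4S)-5-methyl-2-oxo-4-phenyl-1,5-diazocan-1-yl]butyl}benzamide | CN1CCCN(CCCCNC(=O)c2ccccc2)C(=O)C[C@H]1c1ccccc1 | target

**Step count**

Total step count: 9. Longest linear sequence: 9 steps (1 → 15).

**Steps most likely to fail**

Step 6 (with the quaternisation of step 5 that feeds it). The quaternary nitrogen of 9 sits β to the lactam carbonyl. As samarium alkoxide builds up, base-induced β-elimination at the benzylic C–N bond could compete with electron transfer, and incomplete methylation of the hindered N5 would carry unreactive material forward. The fallback changes the order of events and sets out from compound 8. Sodium in liquid NH3/THF at −78 °C with an NH4Cl quench cleaves the N–N bond of the neutral N-acyl hydrazine and should give (S)-4-phenyl-1,5-diazocan-2-one F1. Reductive amination of the secondary amine of F1 with aqueous formaldehyde and NaBH(OAc)3 in 1,2-dichloroethane then installs the methyl group. The route is rejoined at compound 10, and no ammonium centre β to a carbonyl is ever formed.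

Step 4. Intermolecular alkylation may outrun ring closure and join two pyrazolidinones through one C3 unit, or the closure may stall at the bromopropyl stage because carbonate deprotonates the hydrazide too slowly. The fallback forms the two C–N bonds in separate operations and sets out from compound 5. Alkylation at the amine nitrogen with 3-bromopropan-1-ol (K2CO3, MeCN) should give (S)-1-(3-hydroxypropyl)-5-phenylpyrazolidin-3-one F2, which carries no second leaving group and cannot bridge. Treatment with MsCl and Et3N in CH2Cl2 at 0 °C converts it into 3-[(S)-3-oxo-5-phenylpyrazolidin-1-yl]propyl methanesulfonate F3. One equivalent of NaH in THF at 0 °C then deprotonates the hydrazide N–H and closes the pyrazolidine ring by the same 5-exo-tet displacement. The route is rejoined at compound 8.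

Step 2. Transfer of the NBoc group to the primary amine may be slowed by reversible addition of the amine to the released ketone, or may continue to double amination. The fallback makes the N–N bond on an amide anion and sets out from compound 2. Cyclisation of 2 with t-BuMgCl in THF at 0 °C should give the β-lactam (S)-4-phenylazetidin-2-one F4. Deprotonation with NaH and amination of the lactam anion with O-(diphenylphosphinyl)hydroxylamine gives (S)-1-amino-4-phenylazetidin-2-one F5. Methanolic HCl opens the strained ring to the hydrazino ester hydrochloride. The route is rejoined at compound 4, which is neutralised and cyclised to 5 as in step 3.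

**Further compounds**

F1 | step 6 | (S)-4-phenyl-1,5-diazocan-2-one | O=C1C[C@@H](c2ccccc2)NCCCN1
F2 | step 4 | (S)-1-(3-hydroxypropyl)-5-phenylpyrazolidin-3-one | O=C1C[C@@H](c2ccccc2)N(CCCO)N1
F3 | step 4 | 3-[(S)-3-oxo-5-phenylpyrazolidin-1-yl]propyl methanesulfonate | CS(=O)(=O)OCCCN1NC(=O)C[C@H]1c1ccccc1
F4 | step 2 | (S)-4-phenylazetidin-2-one | O=C1C[C@@H](c2ccccc2)N1
F5 | step 2 | (S)-1-amino-4-phenylazetidin-2-one | NN1C(=O)C[C@H]1c1ccccc1
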